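## The problem

Kanzonol T (17) is an isoflavone, a 3-aryl-4H-chromen-4-one, and has no stereocentre, so nothing has to be controlled in three dimensions and no centre can steer another. Ring A carries hydroxyls at C5 and C7 with a 3-hydroxy-3-methylbutyl chain on C6 between them. Ring B is joined through C1' to C3, bears a hydroxyl at C2', and is fused along C3'–C4' to a 2,2-dimethyl-2H-pyran whose oxygen sits on C4'. The difficulties are regiochemical: the chain must end on C6 and not on the equally activated C8, the pyran must close in the angular sense onto C3', and the aryl group must end on C3 of ring C and not on C2. Three features limit late-stage reagents: the tertiary alcohol closes onto a neighbouring phenol oxygen or dehydrates under acid; the chromene C=C bond is lost on hydrogenation and attacked by acids and electrophilic oxidants; and the free polyphenolic chromone is air-sensitive in base and opens at C2 with hot hydroxide. Protecting groups must therefore leave without acid, hydrogen or strong base, which points to silyl ethers and a fluoride end game, and every reduction must be finished before ring B is attached. The feature that opens a short convergent route is ring C: O1 and C4 are ortho substituents of ring A, so cutting C4–C3 and O1–C2 leaves a ring A salicylaldehyde (C4 as formyl carbon, O1 as phenol) and a C2–C3 alkyne carrying ring B. The phenol from which that salicylaldehyde derives has a mirror plane, so its two ortho positions are the same.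

## Retrosynthesis

**17 to 16.** The three O–Si bonds and the C2–Si bond of isoflavone 16 are cut. Silyl ethers are preferred to methyl, benzyl or methoxymethyl ethers, whose removal needs Lewis acid, hydrogen or protic acid, each of which would destroy the chromene or the tertiary alcohol. The skeleton is unchanged, but 16 is stable and carries at C2 the group that directs the key step. The forward reaction must be one fluoride treatment that cleaves all four bonds.

**16 to 8 and 15.** Ring C is cut at C4–C3 and O1–C2, giving salicylaldehyde 8 and silyl alkyne 15. The neighbouring cuts (C3–C1' alone by cross-coupling of a 3-halogenated chromone, or O1–C2 alone after one-carbon insertion into a benzyl ketone) need ring C or its open-chain equivalent to be built on ring A first. The chosen cut joins two fragments of similar size in the ring-forming step and uses the aldehyde oxidation level directly. The forward reaction is an oxidative annulation under trivalent rhodium with Cu(OAc)2. It must place ring B on the carbon that bonds to the acyl group and silicon on the carbon that bonds to oxygen, and it must use the one free hydroxyl of 8.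

**8 to 7.** The C4–C4a bond (formyl group) is cut, leading to phenol 7. Because the two ortho positions of 7 are mirror images, a phenoxide-directed ortho-formylation can give only 8, with the free hydroxyl para to the chain. This replaces the C6 versus C8 question by a symmetry argument. The forward reaction must work without acid or organolithium reagents, which would remove or shift the silyl ethers.

**7 to 1 and 4.** The methyl–carbinol bond is cut to give ketone 6 (forward: MeMgBr). The chain C=C and the 4-O-benzyl bond are then restored to give enone 5 (forward: one hydrogenation does both). The C=C bond is cut to give aldehyde 3 and ylide 4 (forward: Wittig). Aldehyde 3 comes from 2 by silylation, and 2 from 2,4,6-trihydroxybenzaldehyde 1 by benzylation of the para hydroxyl. The benzyl group is chosen because the hydrogenation already needed for the chain removes it, exposing only the hydroxyl that must direct the formylation. The forward sequence needs a para-selective first alkylation.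

**15 to 9 and 10.** The alkynyl C–Si bond is cut to give acetylide 14, which comes from dibromo-olefin 13 and this from aldehyde 12 (forward: Corey–Fuchs homologation with a silyl chloride quench). Aldehyde 12 is the silyl ether of chromene aldehyde 11. The pyran ring of 11 is cut at O–C(Me)2 and at the aryl–vinyl bond, leading to 2,4-dihydroxybenzaldehyde 9 and 3-methylbut-2-enal 10. The formyl group of 9 sets the angular ring fusion by chelating the 2-hydroxyl and becomes the alkyne carbon attached to ring B.

## Roads not taken

**Alternative 1:** Ring A is cut at C7–C8 and C5–C6. Ring C remains as methyl 5-[5-(allyloxy)-2,2-dimethyl-2H-chromen-6-yl]-2-methyl-4-oxo-4H-pyran-3-carboxylate A2, and the missing atoms come from 6,6-dimethyloxan-2-one A3.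
- Forward step: the dienolate formed at the 2-methyl group of A2 would attack the lactone carbonyl of A3; the enolate of the new ketone would close on the ester and, after tautomerisation, give 2'-O-allyl Kanzonol T A1. Deallylation with a zerovalent palladium catalyst such as Pd(PPh3)4 would give 17.
- Merits: A3 brings in the chain and its tertiary alcohol, so the chain position is fixed by construction, and the ring A hydroxyls never need protection.
- Weak points: A3 has acidic α-hydrogens and can quench the dienolate by proton transfer. After the first acylation the most acidic site is C8, so closure from C6 needs a dianion. The alkoxide set free from A3 can add to the electrophilic C2 of the pyranone. A2, with ring B already in place, is itself a multistep target.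
- Comparison: this road is better in protecting-group economy and in leaving no C6 versus C8 question. The chosen plan sets against it that each of its steps is a well-known reaction type on simple aromatic aldehydes, and that its one uncertain point is an orientation, not whether a cascade runs at all.

**Alternative 2:** Ring B is cut at C1'–C6' and C2'–C3', giving 2,2-dimethyl-2H,5H-pyrano[4,3-b]pyran-5-one A5 and the chromone silyl ynol ether A6 (the 3-[(triisopropylsilyloxy)ethynyl]chromone carrying the silylated ring A substituents).
- Forward step: Diels–Alder addition followed by decarboxylative aromatisation would give tetrakis-O-silyl Kanzonol T A4.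
- Merits: the angular pyran and the 2'-oxygen are fixed by the cycloaddition, and no question of C2 versus C3 arylation arises because ring C is made beforehand.
- Weak points: the 4-alkoxy-2-pyranone diene of A5 and the ynol ether of A6 are both electron-rich, so the cycloaddition is mismatched and would need strong heating, under which silyl ynol ethers rearrange and chromenes can ring-open. A6 requires the complete ring A and ring C chromone first, so the 6-alkyl problem and ring C construction are untouched. Four different silyl groups must be handled.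
- Comparison: this road solves the one problem that the chosen plan settles in a single known condensation (step 7) and leaves open the two that the chosen plan addresses. It is more secure in the aryl position on ring C, against which the chosen plan sets only the directing effect of silicon.

**Alternative 3:** Ring C is cut at O1–C8a and C4–C4a, leading to 4-(3-hydroxy-3-methylbutyl)-3,5-bis(methoxymethoxy)-2-(trimethylsilyl)phenyl trifluoromethanesulfonate A8 and methyl 2-[5-(methoxymethoxy)-2,2-dimethyl-2H-chromen-6-yl]-3-oxopropanoate A10.
- Forward step: a fluoride source would convert A8 into the ring A aryne A9. The enolate oxygen of A10 would add to C8a and the resulting aryl anion at C4a would acylate on the ester, giving 5,7,2'-tris-O-methoxymethyl Kanzonol T A7.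
- Merits: room temperature, no transition metal or oxidant, full convergence, and no silicon to remove from C2. The C5 alkoxy group directs the nucleophile to the distal aryne carbon, which is at least as well founded as the silyl control of the chosen plan.
- Weak points: enolates of 1,3-dicarbonyl compounds normally attack arynes through carbon, which leads to insertion into the C–C bond and not to the chromone. A8 is a pentasubstituted benzene whose ortho-silyl triflate must be installed beside a tertiary alcohol. The methoxymethyl ethers of A7 need acid for removal, the condition under which the tertiary alcohol closes onto a neighbouring phenol and the chromene suffers.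
- Comparison: the ring-forming step of this road is milder, but its end game is harsher. The chosen plan sets against it a chromone-forming reaction known for salicylaldehydes and an end game that uses only fluoride.

Key step: step 11

Assumption: in step 11 the silyl alkyne is taken to insert as silyl alkynes do in related metal-mediated annulations, with silicon on the metal-bound carbon; this orientation has not been shown for salicylaldehyde annulation and the fallback for step 11 covers the opposite outcome.

## Route

Step 1
Reactants: 1 2,4,6-trihydroxybenzaldehyde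
Product: 2 4-(benzyloxy)-2,6-dihydroxybenzaldehyde
Conditions: BnBr (1.0 equiv), CsHCO3 (1.1 equiv), MeCN, 60 °C
Reagents that add atoms: benzyl bromide, BrCc1ccccc1
Why: Williamson etherification under acidity control: the weak base ionises mainly the 4-hydroxyl (para to the formyl group, not chelated) while the ortho hydroxyls are held by hydrogen bonding to the carbonyl, as in the 4-O-selective alkylation of 2,4-dihydroxybenzaldehydes; one equivalent of halide limits dialkylation.

Step 2
Reactants: 2 4-(benzyloxy)-2,6-dihydroxybenzaldehyde
Product: 3 4-(benzyloxy)-2,6-bis(tert-butyldimethylsilyloxy)benzaldehyde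
Conditions: TBSCl (3 equiv), imidazole (6 equiv), DMAP (cat.), DMF, rt to 40 °C
Reagents that add atoms: tert-butyldimethylsilyl chloride, CC(C)(C)[Si](C)(C)Cl
Why: Standard silylation of phenols; excess reagent and gentle warming overcome the hydrogen bond of the second ortho hydroxyl, and the benzyl ether keeps the para oxygen distinct.

Step 3
Reactants: 3 4-(benzyloxy)-2,6-bis(tert-butyldimethylsilyloxy)benzaldehyde; 4 1-(triphenylphosphoranylidene)propan-2-one
Product: 5 (E)-4-[4-(benzyloxy)-2,6-bis(tert-butyldimethylsilyloxy)phenyl]but-3-en-2-one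
Conditions: toluene, 110 °C
Reagents that add atoms: none
Why: Wittig olefination with a ketone-stabilised ylide should give the E enone; the geometry is of no consequence because the double bond is reduced in step 4.

Step 4
Reactants: 5 (E)-4-[4-(benzyloxy)-2,6-bis(tert-butyldimethylsilyloxy)phenyl]but-3-en-2-one
Product: 6 4-[2,6-bis(tert-butyldimethylsilyloxy)-4-hydroxyphenyl]butan-2-one
Conditions: H2 (1 atm), 10% Pd/C, EtOAc, rt
Reagents that add atoms: none
Why: Catalytic hydrogenation should saturate the conjugated C=C bond and hydrogenolyse the benzyl ether in one operation, exposing only the para hydroxyl; aryl silyl ethers and the saturated ketone are inert under these conditions.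

Step 5
Reactants: 6 4-[2,6-bis(tert-butyldimethylsilyloxy)-4-hydroxyphenyl]butan-2-one
Product: 7 3,5-bis(tert-butyldimethylsilyloxy)-4-(3-hydroxy-3-methylbutyl)phenol
Conditions: MeMgBr (3.5 equiv), THF, −78 to 0 °C; aq. NH4Cl
Reagents that add atoms: methylmagnesium bromide, C[Mg]Br
Why: Grignard addition to the methyl ketone after the first equivalent has deprotonated the phenol; low temperature keeps the aryl silyl ethers in place, and the product has the mirror plane on which step 6 relies.

Step 6
Reactants: 7 3,5-bis(tert-butyldimethylsilyloxy)-4-(3-hydroxy-3-methylbutyl)phenol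
Product: 8 4,6-bis(tert-butyldimethylsilyloxy)-2-hydroxy-5-(3-hydroxy-3-methylbutyl)benzaldehyde
Conditions: MgCl2 (3 equiv), Et3N (6 equiv), (CH2O)n (8 equiv), THF, 65 °C
Reagents that add atoms: paraformaldehyde (as formaldehyde), C=O
Why: Magnesium-mediated ortho-formylation of phenols (Casnati–Skattebøl): ortho-hydroxymethylation within the magnesium chelate followed by hydride transfer to a second formaldehyde; the two ortho positions are equivalent, so only one aldehyde can form, with the free hydroxyl para to the chain, and the conditions involve neither acid nor organolithium reagents.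

Step 7
Reactants: 9 2,4-dihydroxybenzaldehyde; 10 3-methylbut-2-enal
Product: 11 5-hydroxy-2,2-dimethyl-2H-chromene-6-carbaldehyde
Conditions: pyridine, 140 °C (sealed tube)
Reagents that add atoms: none
Why: Chromenylation of a resorcinol (formal [3+3] annulation): condensation of the enal at C3 of the ring, dehydration and oxa-6π electrocyclisation; the 2-hydroxyl is chelated to the formyl group, so the pyran should close through the 4-oxygen and give the angular 5-hydroxy-6-formyl chromene.

Step 8
Reactants: 11 5-hydroxy-2,2-dimethyl-2H-chromene-6-carbaldehyde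
Product: 12 5-(tert-butyldimethylsilyloxy)-2,2-dimethyl-2H-chromene-6-carbaldehyde
Conditions: TBSCl (1.5 equiv), imidazole (3 equiv), DMAP (cat.), DMF, 40 °C
Reagents that add atoms: tert-butyldimethylsilyl chloride, CC(C)(C)[Si](C)(C)Cl
Why: Silylation of a chelated phenol; the silyl ether blocks cyclisation of the later ortho-alkynylphenol to a benzofuran and leaves with fluoride at the end.

Step 9
Reactants: 12 5-(tert-butyldimethylsilyloxy)-2,2-dimethyl-2H-chromene-6-carbaldehyde
Product: 13 5-(tert-butyldimethylsilyloxy)-6-(2,2-dibromoethenyl)-2,2-dimethyl-2H-chromene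
Conditions: CBr4 (2 equiv), PPh3 (2 equiv), Zn dust (2 equiv), CH2Cl2, rt
Reagents that add atoms: carbon tetrabromide, BrC(Br)(Br)Br
Why: First stage of the Corey–Fuchs homologation, a Wittig-type reaction of the dibromomethylene ylide; forming the ylide with zinc avoids Ph3PBr2, which could attack the silyl ether or the chromene.

Step 10
Reactants: 13 5-(tert-butyldimethylsilyloxy)-6-(2,2-dibromoethenyl)-2,2-dimethyl-2H-chromene
Product: 15 5-(tert-butyldimethylsilyloxy)-2,2-dimethyl-6-[(trimethylsilyl)ethynyl]-2H-chromene, via lithium acetylide 14 (not isolated)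
Conditions: n-BuLi (2.2 equiv), THF, −78 °C; then TMSCl (2.5 equiv), −78 °C to rt
Reagents that add atoms: chlorotrimethylsilane, C[Si](C)(C)Cl
Why: Second stage of the Corey–Fuchs sequence: bromine–lithium exchange and Fritsch–Buttenberg–Wiechell rearrangement give the lithium acetylide, which is C-silylated in the same flask; at −78 °C the aryl silyl ether should tolerate n-BuLi.

Step 11
Reactants: 8 4,6-bis(tert-butyldimethylsilyloxy)-2-hydroxy-5-(3-hydroxy-3-methylbutyl)benzaldehyde; 15 5-(tert-butyldimethylsilyloxy)-2,2-dimethyl-6-[(trimethylsilyl)ethynyl]-2H-chromene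
Product: 16 5,7-bis(tert-butyldimethylsilyloxy)-3-[5-(tert-butyldimethylsilyloxy)-2,2-dimethyl-2H-chromen-6-yl]-6-(3-hydroxy-3-methylbutyl)-2-(trimethylsilyl)-4H-chromen-4-one
Conditions: [Cp*RhCl2]2 (5 mol %), anhydrous Cu(OAc)2 (2.2 equiv), 15 (1.3 equiv), toluene, 110 °C, argon
Reagents that add atoms: none
Why: The phenoxide of 8 binds trivalent rhodium and acetate-assisted cleavage of the formyl C–H bond gives a five-membered acyl rhodacycle; 15 inserts into the Rh–acyl bond, C–O reductive elimination from the seven-membered oxa-rhodacycle closes ring C, and Cu(OAc)2 (divalent copper) returns monovalent rhodium to the trivalent state. The closest known reaction type is the rhodium-catalysed oxidative annulation of salicylaldehydes with internal alkynes to 2,3-disubstituted chromones. Ring C closes as a six-membered pyranone in a formal [4+2] mode (O1, C8a, C4a and C4 from 8; C2 and C3 from 15), the last bond being O1–C2. No stereocentre is formed. The step needs insertion with ring B on the carbon that bonds to the acyl group (C3) and silicon on the rhodium-bound carbon (C2): silicon stabilises a metal on its own carbon and positive character on the neighbouring one, and the Me3Si group avoids the forming C–C bond, as in Larock-type annulations of silyl alkynes. Site selectivity is built into 8, whose only free phenol is the one para to the chain, so O1 and the 6-alkyl pattern are fixed. A non-polar solvent and anhydrous Cu(OAc)2 are chosen so that the alkynyl C–Si bond is not cut and copper-mediated alkyne dimerisation does not precede insertion; loss of silicon after ring closure would be harmless because step 12 removes it anyway.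

Step 12
Reactants: 16 5,7-bis(tert-butyldimethylsilyloxy)-3-[5-(tert-butyldimethylsilyloxy)-2,2-dimethyl-2H-chromen-6-yl]-6-(3-hydroxy-3-methylbutyl)-2-(trimethylsilyl)-4H-chromen-4-one
Product: 17 Kanzonol T, 5,7-dihydroxy-3-(5-hydroxy-2,2-dimethyl-2H-chromen-6-yl)-6-(3-hydroxy-3-methylbutyl)-4H-chromen-4-one
Conditions: Bu4NF (6 equiv), wet THF, 0 °C to rt; AcOH quench
Reagents that add atoms: none
Why: Fluoride-induced desilylation: the three aryl silyl ethers are cleaved and the C2–Si bond is broken through a pentacoordinate silicate, the departing sp2 carbon being attached to the ring oxygen and the most acidic C–H site of the chromone; fluoride spares the tertiary alcohol and the chromene that acid would destroy.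

## Compound list

1 | 2,4,6-trihydroxybenzaldehyde | O=Cc1c(O)cc(O)cc1O | starting material
2 | 4-(benzyloxy)-2,6-dihydroxybenzaldehyde | O=Cc1c(O)cc(OCc2ccccc2)cc1O | intermediate
3 | 4-(benzyloxy)-2,6-bis(tert-butyldimethylsilyloxy)benzaldehyde | O=Cc1c(O[Si](C)(C)C(C)(C)C)cc(OCc2ccccc2)cc1O[Si](C)(C)C(C)(C)C | intermediate
4 | 1-(triphenylphosphoranylidene)propan-2-one | CC(=O)C=P(c1ccccc1)(c1ccccc1)c1ccccc1 | starting material
5 | (E)-4-[4-(benzyloxy)-2,6-bis(tert-butyldimethylsilyloxy)phenyl]but-3-en-2-one | CC(=O)/C=C/c1c(O[Si](C)(C)C(C)(C)C)cc(OCc2ccccc2)cc1O[Si](C)(C)C(C)(C)C | intermediate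
6 | 4-[2,6-bis(tert-butyldimethylsilyloxy)-4-hydroxyphenyl]butan-2-one | CC(=O)CCc1c(O[Si](C)(C)C(C)(C)C)cc(O)cc1O[Si](C)(C)C(C)(C)C | intermediate
7 | 3,5-bis(tert-butyldimethylsilyloxy)-4-(3-hydroxy-3-methylbutyl)phenol | CC(C)(O)CCc1c(O[Si](C)(C)C(C)(C)C)cc(O)cc1O[Si](C)(C)C(C)(C)C | intermediate
8 | 4,6-bis(tert-butyldimethylsilyloxy)-2-hydroxy-5-(3-hydroxy-3-methylbutyl)benzaldehyde | CC(C)(O)CCc1c(O[Si](C)(C)C(C)(C)C)cc(O)c(C=O)c1O[Si](C)(C)C(C)(C)C | intermediate
9 | 2,4-dihydroxybenzaldehyde | O=Cc1ccc(O)cc1O | starting material
10 | 3-methylbut-2-enal | CC(C)=CC=O | starting material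
11 | 5-hydroxy-2,2-dimethyl-2H-chromene-6-carbaldehyde | O=Cc1ccc2OC(C)(C)C=Cc2c1O | intermediate
12 | 5-(tert-butyldimethylsilyloxy)-2,2-dimethyl-2H-chromene-6-carbaldehyde | O=Cc1ccc2OC(C)(C)C=Cc2c1O[Si](C)(C)C(C)(C)C | intermediate
13 | 5-(tert-butyldimethylsilyloxy)-6-(2,2-dibromoethenyl)-2,2-dimethyl-2H-chromene | BrC(Br)=Cc1ccc2OC(C)(C)C=Cc2c1O[Si](C)(C)C(C)(C)C | intermediate
14 | lithium [5-(tert-butyldimethylsilyloxy)-2,2-dimethyl-2H-chromen-6-yl]acetylide | [Li]C#Cc1ccc2OC(C)(C)C=Cc2c1O[Si](C)(C)C(C)(C)C | intermediate (not isolated)
15 | 5-(tert-butyldimethylsilyloxy)-2,2-dimethyl-6-[(trimethylsilyl)ethynyl]-2H-chromene | C[Si](C)(C)C#Cc1ccc2OC(C)(C)C=Cc2c1O[Si](C)(C)C(C)(C)C | intermediate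
16 | 5,7-bis(tert-butyldimethylsilyloxy)-3-[5-(tert-butyldimethylsilyloxy)-2,2-dimethyl-2H-chromen-6-yl]-6-(3-hydroxy-3-methylbutyl)-2-(trimethylsilyl)-4H-chromen-4-one | CC(C)(O)CCc1c(O[Si](C)(C)C(C)(C)C)cc2oc([Si](C)(C)C)c(-c3ccc4OC(C)(C)C=Cc4c3O[Si](C)(C)C(C)(C)C)c(=O)c2c1O[Si](C)(C)C(C)(C)C | intermediate
17 | Kanzonol T | CC(C)(O)CCc1c(O)cc2occ(-c3ccc4c(c3O)C=CC(C)(C)O4)c(=O)c2c1O | target

## Step count and least certain steps

Total: 12 steps. Longest linear sequence: 8 steps (steps 1 to 6, 11 and 12); the ring B branch (steps 7 to 10) joins at step 11.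

**Step 11 (key step).**
- Risk: insertion of the alkyne in the opposite sense (ring B on the rhodium-bound carbon); loss of the alkynyl silicon before insertion followed by copper-mediated alkyne dimerisation; or insertion so slow between two partners flanked by ortho silyloxy groups that decarbonylation of the acyl rhodium species competes.
- Fallback: the two bonds are made one after the other by carbonyl chemistry, setting out from 8 and 12 and returning at 17.
- Phenol 8 is capped with Et3SiCl and imidazole as 4,6-bis(tert-butyldimethylsilyloxy)-5-(3-hydroxy-3-methylbutyl)-2-(triethylsilyloxy)benzaldehyde F1.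
- Aldehyde 12 is condensed with TsNHNH2 to N'-{(E)-[5-(tert-butyldimethylsilyloxy)-2,2-dimethyl-2H-chromen-6-yl]methylidene}-4-methylbenzenesulfonohydrazide F2.
- Heating F1 and F2 with K2CO3 in dioxane (Bamford–Stevens loss of sulfinate, carbonyl addition, hydride shift with extrusion of dinitrogen) should join C4 to C3 in 1-[2,4-bis(tert-butyldimethylsilyloxy)-3-(3-hydroxy-3-methylbutyl)-6-(triethylsilyloxy)phenyl]-2-[5-(tert-butyldimethylsilyloxy)-2,2-dimethyl-2H-chromen-6-yl]ethan-1-one F3.
- AcOH–THF–H2O releases the more labile triethylsilyl ether to give 1-[2,4-bis(tert-butyldimethylsilyloxy)-6-hydroxy-3-(3-hydroxy-3-methylbutyl)phenyl]-2-[5-(tert-butyldimethylsilyloxy)-2,2-dimethyl-2H-chromen-6-yl]ethan-1-one F4.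
- Me2NCH(OMe)2 in toluene at 90 °C supplies C2 and closes ring C through O1–C2, giving 5,7-bis(tert-butyldimethylsilyloxy)-3-[5-(tert-butyldimethylsilyloxy)-2,2-dimethyl-2H-chromen-6-yl]-6-(3-hydroxy-3-methylbutyl)-4H-chromen-4-one F5, which the conditions of step 12 convert into 17.

**Step 1.**
- Risk: over-alkylation, alkylation at an ortho oxygen, or C-benzylation of the very electron-rich ring would erode the selectivity for the para oxygen.
- Fallback: the para oxygen is introduced last instead of being differentiated first, setting out from ylide 4 and returning at 7.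
- Commercial 2,6-dihydroxybenzaldehyde F6 is silylated (TBSCl, imidazole, DMF) to 2,6-bis(tert-butyldimethylsilyloxy)benzaldehyde F7.
- F7 with 4 gives (E)-4-[2,6-bis(tert-butyldimethylsilyloxy)phenyl]but-3-en-2-one F8.
- Hydrogenation (H2, Pd/C) gives 4-[2,6-bis(tert-butyldimethylsilyloxy)phenyl]butan-2-one F9, and MeMgBr gives 4-[2,6-bis(tert-butyldimethylsilyloxy)phenyl]-2-methylbutan-2-ol F10.
- Sterically governed C–H borylation ([Ir(OMe)(cod)]2, 4,4'-di-tert-butyl-2,2'-bipyridine, B2pin2, THF, 70 °C) can reach only the ring C–H para to the chain, the other two being flanked by silyloxy groups. It should give 4-[2,6-bis(tert-butyldimethylsilyloxy)-4-(4,4,5,5-tetramethyl-1,3,2-dioxaborolan-2-yl)phenyl]-2-methylbutan-2-ol F11; the tertiary hydroxyl, if borylated, is restored on work-up.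
- NaBO3·4H2O in THF–water oxidises the C–B bond to the hydroxyl of 7.

**Step 3.**
- Risk: stalled olefination at a carbonyl flanked by two bulky silyloxy groups, with silyl loss on prolonged heating.
- Fallback: the order of silylation and olefination is exchanged, setting out from 2 and returning at 5.
- Diol 2 reacts with 4 in refluxing toluene to give (E)-4-[4-(benzyloxy)-2,6-dihydroxyphenyl]but-3-en-2-one F12, whose carbonyl partner was not shielded.
- F12 is then bis-silylated (TBSCl, imidazole, DMF) to 5.

**Step 6.**
- Risk: incomplete formylation at a carbon lying between the hydroxyl and a silyloxy group, and loss of a silyl ether on prolonged heating with Et3N and MgCl2.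
- Fallback: halogenation followed by palladium-catalysed formylation, setting out from 7 and returning at 8.
- NBS (1 equiv, CH2Cl2, −78 to 0 °C) brominates one of the two equivalent ortho positions to give 2-bromo-3,5-bis(tert-butyldimethylsilyloxy)-4-(3-hydroxy-3-methylbutyl)phenol F13.
- Reductive carbonylation (Pd(OAc)2, di(1-adamantyl)-n-butylphosphine, CO/H2, TMEDA, toluene, 100 °C) replaces bromine by the formyl group and gives 8.

**Step 10.**
- Risk: attack of n-BuLi at the silicon of the aryl silyl ether, or migration of that silyl group from oxygen to a carbanionic carbon.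
- Fallback: a diazo-based homologation (Colvin rearrangement) that by-passes 13, setting out from 12 and returning at 15.
- Lithiated trimethylsilyldiazomethane (Me3SiCHN2, LiN(i-Pr)2, THF, −78 to 0 °C) converts 12 into 5-(tert-butyldimethylsilyloxy)-6-ethynyl-2,2-dimethyl-2H-chromene F14.
- LiN(SiMe3)2 followed by TMSCl gives 15.

## Further compounds

F1 | step 11 | 4,6-bis(tert-butyldimethylsilyloxy)-5-(3-hydroxy-3-methylbutyl)-2-(triethylsilyloxy)benzaldehyde | CC(C)(O)CCc1c(O[Si](C)(C)C(C)(C)C)cc(O[Si](CC)(CC)CC)c(C=O)c1O[Si](C)(C)C(C)(C)C
F2 | step 11 | N'-{(E)-[5-(tert-butyldimethylsilyloxy)-2,2-dimethyl-2H-chromen-6-yl]methylidene}-4-methylbenzenesulfonohydrazide | Cc1ccc(cc1)S(=O)(=O)N/N=C/c1ccc2OC(C)(C)C=Cc2c1O[Si](C)(C)C(C)(C)C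
F3 | step 11 | 1-[2,4-bis(tert-butyldimethylsilyloxy)-3-(3-hydroxy-3-methylbutyl)-6-(triethylsilyloxy)phenyl]-2-[5-(tert-butyldimethylsilyloxy)-2,2-dimethyl-2H-chromen-6-yl]ethan-1-one | CC(C)(O)CCc1c(O[Si](C)(C)C(C)(C)C)cc(O[Si](CC)(CC)CC)c(C(=O)Cc2ccc3OC(C)(C)C=Cc3c2O[Si](C)(C)C(C)(C)C)c1O[Si](C)(C)C(C)(C)C
F4 | step 11 | 1-[2,4-bis(tert-butyldimethylsilyloxy)-6-hydroxy-3-(3-hydroxy-3-methylbutyl)phenyl]-2-[5-(tert-butyldimethylsilyloxy)-2,2-dimethyl-2H-chromen-6-yl]ethan-1-one | CC(C)(O)CCc1c(O[Si](C)(C)C(C)(C)C)cc(O)c(C(=O)Cc2ccc3OC(C)(C)C=Cc3c2O[Si](C)(C)C(C)(C)C)c1O[Si](C)(C)C(C)(C)C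
F5 | step 11 | 5,7-bis(tert-butyldimethylsilyloxy)-3-[5-(tert-butyldimethylsilyloxy)-2,2-dimethyl-2H-chromen-6-yl]-6-(3-hydroxy-3-methylbutyl)-4H-chromen-4-one | CC(C)(O)CCc1c(O[Si](C)(C)C(C)(C)C)cc2occ(-c3ccc4OC(C)(C)C=Cc4c3O[Si](C)(C)C(C)(C)C)c(=O)c2c1O[Si](C)(C)C(C)(C)C
F6 | step 1 | 2,6-dihydroxybenzaldehyde (purchased) | O=Cc1c(O)cccc1O
F7 | step 1 | 2,6-bis(tert-butyldimethylsilyloxy)benzaldehyde | O=Cc1c(O[Si](C)(C)C(C)(C)C)cccc1O[Si](C)(C)C(C)(C)C
F8 | step 1 | (E)-4-[2,6-bis(tert-butyldimethylsilyloxy)phenyl]but-3-en-2-one | CC(=O)/C=C/c1c(O[Si](C)(C)C(C)(C)C)cccc1O[Si](C)(C)C(C)(C)C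
F9 | step 1 | 4-[2,6-bis(tert-butyldimethylsilyloxy)phenyl]butan-2-one | CC(=O)CCc1c(O[Si](C)(C)C(C)(C)C)cccc1O[Si](C)(C)C(C)(C)C
F10 | step 1 | 4-[2,6-bis(tert-butyldimethylsilyloxy)phenyl]-2-methylbutan-2-ol | CC(C)(O)CCc1c(O[Si](C)(C)C(C)(C)C)cccc1O[Si](C)(C)C(C)(C)C
F11 | step 1 | 4-[2,6-bis(tert-butyldimethylsilyloxy)-4-(4,4,5,5-tetramethyl-1,3,2-dioxaborolan-2-yl)phenyl]-2-methylbutan-2-ol | CC(C)(O)CCc1c(O[Si](C)(C)C(C)(C)C)cc(B2OC(C)(C)C(C)(C)O2)cc1O[Si](C)(C)C(C)(C)C
F12 | step 3 | (E)-4-[4-(benzyloxy)-2,6-dihydroxyphenyl]but-3-en-2-one | CC(=O)/C=C/c1c(O)cc(OCc2ccccc2)cc1O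
F13 | step 6 | 2-bromo-3,5-bis(tert-butyldimethylsilyloxy)-4-(3-hydroxy-3-methylbutyl)phenol | CC(C)(O)CCc1c(O[Si](C)(C)C(C)(C)C)cc(O)c(Br)c1O[Si](C)(C)C(C)(C)C
F14 | step 10 | 5-(tert-butyldimethylsilyloxy)-6-ethynyl-2,2-dimethyl-2H-chromene | C#Cc1ccc2OC(C)(C)C=Cc2c1O[Si](C)(C)C(C)(C)C
A1 | alternative 1 | 2'-O-allyl Kanzonol T | CC(C)(O)CCc1c(O)cc2occ(-c3ccc4OC(C)(C)C=Cc4c3OCC=C)c(=O)c2c1O
A2 | alternative 1 | methyl 5-[5-(allyloxy)-2,2-dimethyl-2H-chromen-6-yl]-2-methyl-4-oxo-4H-pyran-3-carboxylate | COC(=O)c1c(C)occ(-c2ccc3OC(C)(C)C=Cc3c2OCC=C)c1=O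
A3 | alternative 1 | 6,6-dimethyloxan-2-one | CC1(C)CCCC(=O)O1
A4 | alternative 2 | tetrakis-O-silyl Kanzonol T | CC(C)(O[Si](CC)(CC)CC)CCc1c(O[Si](C)(C)C(C)(C)C)cc2occ(-c3ccc4OC(C)(C)C=Cc4c3O[Si](C(C)C)(C(C)C)C(C)C)c(=O)c2c1O[Si](C)(C)C(C)(C)C
A5 | alternative 2 | 2,2-dimethyl-2H,5H-pyrano[4,3-b]pyran-5-one | O=c1occc2OC(C)(C)C=Cc12
A6 | alternative 2 | 5,7-bis(tert-butyldimethylsilyloxy)-6-[3-methyl-3-(triethylsilyloxy)butyl]-3-[(triisopropylsilyloxy)ethynyl]-4H-chromen-4-one | CC(C)(O[Si](CC)(CC)CC)CCc1c(O[Si](C)(C)C(C)(C)C)cc2occ(C#CO[Si](C(C)C)(C(C)C)C(C)C)c(=O)c2c1O[Si](C)(C)C(C)(C)C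
A7 | alternative 3 | 5,7,2'-tris-O-methoxymethyl Kanzonol T | CC(C)(O)CCc1c(OCOC)cc2occ(-c3ccc4OC(C)(C)C=Cc4c3OCOC)c(=O)c2c1OCOC
A8 | alternative 3 | 4-(3-hydroxy-3-methylbutyl)-3,5-bis(methoxymethoxy)-2-(trimethylsilyl)phenyl trifluoromethanesulfonate | CC(C)(O)CCc1c(OCOC)cc(OS(=O)(=O)C(F)(F)F)c([Si](C)(C)C)c1OCOC
A9 | alternative 3 | 4-(3-hydroxy-3-methylbutyl)-3,5-bis(methoxymethoxy)-1,2-didehydrobenzene (ring A aryne) | COCOC1=C(CCC(C)(C)O)C(OCOC)=CC#C1
A10 | alternative 3 | methyl 2-[5-(methoxymethoxy)-2,2-dimethyl-2H-chromen-6-yl]-3-oxopropanoate | COC(=O)C(C=O)c1ccc2OC(C)(C)C=Cc2c1OCOC
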